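**The question.** I was asked what target this flask would hold at 2.5 h, and whether spring or winter would raise it.

all flasks: gas phase 200 mM (held)

| run | substrate | remark | time |
|---|---|---|---|
| birch | 3 M | the very flask that is asked about, followed so far |  |
| flask | 3.0 M |  | 2.5 h |

- birch (time / min: target / %, substrate / %): 20.0: 45.1, 0.3; 40.0: 13.9, 0; 60.0: 10.8, 0; 80.0: 9.7, 0

(scatter of a reading: 0.5 percentage points)

- what was read earlier has a scatter of 0.5 percentage points, one standard deviation
- at the start none of the gas phase is in solution

1. the target standing at 2.5 h, as a percentage of the substrate charged
2. the change that raises the amount of target at 2.5 h, in percent of the substrate charged most ("none" if none brings more than 2 percentage points) (spring / winter / none)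
3. amount of target at 2.5 h, in percent of the substrate charged, after winter

- spring: doubling the transfer coefficient of the gas phase, all else as stated
- winter: doubling the saturation concentration of gas phase, all else as stated

**In the flask.** Substrate read 0 % from 40.0 min on. Target then lost 3.1 percentage points and next 1.1 points, a smaller loss, with the gas phase held. I read this as a balance between target and the lost part. At a balance the forward and back rates match, so time drops out. I divided the lost fraction by the target fraction at 80.0 min. This standing ratio, the equilibrium constant if my reading holds, came to 9.31.

**On arrival.** My reckoning put target at 9.70 % at 2.5 h, a figure from one reading with a scatter of 0.5 points.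

**Do not touch.** My ratio held no gas term. So I left spring and winter alone and expected 9.70 % after winter too.

**The forecast.** It gave 9 %, from 8.2 % to 9.5 %, with best none. After winter it gave 3 %, from 0.3 % to 6.5 %, since winter “doubles the dissolved gas and so the late consumption of target”. My winter figure differed.

**The result.** The flask gave 10.0 %, best none, and 10.0 % after winter.

    2 dissolved gas → homo dimer (k = 8.01 /M/min)
    gas phase ⇌ dissolved gas, rate k2*(csat - [dissolved gas]) (kL = 0.809 /min)
    substrate + dissolved gas → target (k = 28.5 /M/min)
    target ⇌ isomer of the product (K = 8.98, k = 0.0950 /min)

**Where they parted.** They parted on winter, 3 % against 10.0 %. The relaxation half-life of target and isomer of the product, both ways together, was 0.109 h, shorter than the 2.5 h, and at 2.50 h this flask held 10.0 % target beside 90.0 % isomer of the product, where my ratio of 9.31 had given 9.70 % target.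

**The neighbour.** For the same flask left until 40 min, my ratio of 9.31 gave a standing target of 9.70 %. That flask held 14.3 % target and 85.7 % isomer of the product, a ratio of 5.99, lower than 9.31.

The readings are calculated for an exercise, noise included.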